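A direct plan would take the benzyl-protected o-alkynylphenol A1, reached by Sonogashira coupling, and would close the furan ring by carbonylative heteroannulation with the aryl iodide A2 to the 7-acetyl-3-aroyl-2-arylbenzofuran A3.
The last aryl group would come from a Claisen–Schmidt condensation of A3 to the chalcone A4, followed by hydrogenation and hydrogenolysis.
Three steps would be weakest.
The carbonylative annulation would need the carbonyl insertion to outrun direct aryl transfer and plain cycloisomerisation at a hindered, ketone-chelated phenoxide.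
The masking of that phenol as an acetate before the Sonogashira coupling and its release afterwards would add two steps without adding complexity.
The late aldol condensation would have to enolise the most hindered ketone of A3, and the reduction after it would have to stop at the C=C bond of A4 while six benzyl ethers are cleaved.

The route opens the furan ring at both O1–C2 and C3–C3a, so that the target falls into a partly methylated phloretin, which already holds the benzo ring with its complete 7-acyl chain, and a diaryl ynone. The single free phenol of the phloretin ether adds to the ynone, and the key step then joins the vinylic carbon to the unfunctionalised C–H next to that oxygen (the future C3a, activated by three oxygen substituents of the benzo ring) by palladium-catalysed twofold C–H coupling; the ynone polarity has already placed the aryl group at C2 and the aroyl group at C3. Aryl halide, carbonyl insertion, phenol masking, late aldol condensation and enone reduction all disappear.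

Key step: step 4

Assumption: the conjugate addition of step 3 is taken to give the (2Z) alkene by anti addition. Should the (2E) isomer form as well, it would be carried on with it, because step 4 does not depend on the alkene geometry. The target is achiral, so no stereocentre has to be set.

Step 1
Reactants: 1 phloretin, 3-(4-hydroxyphenyl)-1-(2,4,6-trihydroxyphenyl)propan-1-one
Product: 2 1-(2-hydroxy-4,6-dimethoxyphenyl)-3-(4-methoxyphenyl)propan-1-one
Conditions: Me2SO4 (3.1 equiv), K2CO3 (3.5 equiv), acetone, reflux
Reagents that add atoms: dimethyl sulfate, COS(=O)(=O)OC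
Why: Williamson ether synthesis with a hard methylating agent, in which the hydroxyl para to the ketone, the hydroxyl of the 4-hydroxyphenyl group and one of the two ortho hydroxyls are O-methylated, while the last ortho hydroxyl, held in a hydrogen bond to the ketone, is the least nucleophilic and should stay free.

Step 2
Reactants: 3 2,4-dimethoxybenzoyl chloride; 4 1-ethynyl-4-methoxybenzene
Product: 5 1-(2,4-dimethoxyphenyl)-3-(4-methoxyphenyl)prop-2-yn-1-one
Conditions: PdCl2(PPh3)2 (2 mol %), CuI (4 mol %), Et3N (1.2 equiv), THF, rt, argon
Reagents that add atoms: none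
Why: Acyl Sonogashira coupling, in which the acid chloride adds oxidatively to zerovalent palladium, the copper acetylide formed from 4 transmetalates and reductive elimination gives the ynone at room temperature, where decarbonylation should not compete and the small amount of amine cannot add to the product.

Step 3
Reactants: 2 1-(2-hydroxy-4,6-dimethoxyphenyl)-3-(4-methoxyphenyl)propan-1-one; 5 1-(2,4-dimethoxyphenyl)-3-(4-methoxyphenyl)prop-2-yn-1-one
Product: 6 (2Z)-3-{3,5-dimethoxy-2-[3-(4-methoxyphenyl)propanoyl]phenoxy}-1-(2,4-dimethoxyphenyl)-3-(4-methoxyphenyl)prop-2-en-1-one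
Conditions: Cs2CO3 (0.3 equiv), MeCN, rt to 50 °C; aq. NH4Cl
Reagents that add atoms: none
Why: Base-catalysed oxa-Michael addition (hydroaryloxylation of an ynone), in which the only free phenoxide of 2 attacks the alkyne carbon beta to the ketone, the one that carries the 4-methoxyphenyl group, and protonation of the allenolate anti to the new C–O bond should give the (2Z) vinylogous ester, a substoichiometric base limiting enolisation of the propanoyl chain.

Step 4
Reactants: 6 (2Z)-3-{3,5-dimethoxy-2-[3-(4-methoxyphenyl)propanoyl]phenoxy}-1-(2,4-dimethoxyphenyl)-3-(4-methoxyphenyl)prop-2-en-1-one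
Product: 7 1-[3-(2,4-dimethoxybenzoyl)-4,6-dimethoxy-2-(4-methoxyphenyl)-1-benzofuran-7-yl]-3-(4-methoxyphenyl)propan-1-one
Conditions: Pd(OAc)2 (10 mol %), PPh3 (10 mol %), CF3CO2Ag (2.2 equiv), 4 Å MS, PhCl, 110 °C, sealed tube
Reagents that add atoms: none
Why: Electrophilic palladation of the push-pull alkene of 6 at its only vinylic C–H (the carbon alpha to the ketone) and loss of the proton give a vinyl species of divalent palladium; this palladates the neighbouring arene at the one free position ortho to the ether oxygen to form a six-membered oxapalladacycle, and reductive elimination makes the C3–C3a bond, the zerovalent palladium being returned to divalent palladium by two equivalents of CF3CO2Ag. The closest known reaction type is the palladium-catalysed intramolecular dehydrogenative C–H/C–H coupling of 3-aryloxyacrylates to benzofuran-3-carboxylates and of N-aryl enaminones to 3-acylindoles. The furan ring is the only ring closed, by C–C bond formation in a formal 5-endo sense that the palladacycle makes possible, and since the product is aromatic no stereocentre arises. The step needs site selectivity on the arene and indifference to the alkene geometry: the other ortho position carries the acyl chain, so only the C–H between the vinyloxy and methoxy groups (ortho, ortho and para to three oxygen donors) can close a five-membered ring, and the C-palladated oxocarbenium intermediate rotates freely about the former C=C bond, so the (2Z) geometry of 6 should be no obstacle. The placement of the aryl group at C2 and the aroyl group at C3 is already fixed in 6 by the polarity of the ynone. The saturated 7-acyl chain and the methyl ethers should be inert in a non-coordinating solvent, without dimethyl sulfoxide, which would favour desaturation of the ketone.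

Step 5
Reactants: 7 1-[3-(2,4-dimethoxybenzoyl)-4,6-dimethoxy-2-(4-methoxyphenyl)-1-benzofuran-7-yl]-3-(4-methoxyphenyl)propan-1-one
Product: 8 1-[3-(2,4-dihydroxybenzoyl)-4,6-dihydroxy-2-(4-hydroxyphenyl)-1-benzofuran-7-yl]-3-(4-hydroxyphenyl)propan-1-one (CNP0181782.0, achiral)
Conditions: BBr3 (15 equiv), CH2Cl2, −78 °C to rt; then H2O, 0 °C
Reagents that add atoms: none
Why: Lewis-acid cleavage of aryl methyl ethers (coordination of boron to oxygen, then SN2 attack of bromide on the methyl group), assisted by chelation at the ethers next to a ketone and expected to leave the ketones, the furan and the saturated chain untouched, with hydrolysis of the aryl borates on work-up freeing the six phenols.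

Compound list
1 | phloretin, 3-(4-hydroxyphenyl)-1-(2,4,6-trihydroxyphenyl)propan-1-one | O=C(CCc1ccc(O)cc1)c1c(O)cc(O)cc1O | starting material
2 | 1-(2-hydroxy-4,6-dimethoxyphenyl)-3-(4-methoxyphenyl)propan-1-one | COc1ccc(CCC(=O)c2c(O)cc(OC)cc2OC)cc1 | intermediate
3 | 2,4-dimethoxybenzoyl chloride | COc1ccc(C(=O)Cl)c(OC)c1 | starting material
4 | 1-ethynyl-4-methoxybenzene | C#Cc1ccc(OC)cc1 | starting material
5 | 1-(2,4-dimethoxyphenyl)-3-(4-methoxyphenyl)prop-2-yn-1-one | COc1ccc(C#CC(=O)c2ccc(OC)cc2OC)cc1 | intermediate
6 | (2Z)-3-{3,5-dimethoxy-2-[3-(4-methoxyphenyl)propanoyl]phenoxy}-1-(2,4-dimethoxyphenyl)-3-(4-methoxyphenyl)prop-2-en-1-one | COc1ccc(cc1)/C(Oc1cc(OC)cc(OC)c1C(=O)CCc1ccc(OC)cc1)=C/C(=O)c1ccc(OC)cc1OC | intermediate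
7 | 1-[3-(2,4-dimethoxybenzoyl)-4,6-dimethoxy-2-(4-methoxyphenyl)-1-benzofuran-7-yl]-3-(4-methoxyphenyl)propan-1-one | O=C(CCc1ccc(OC)cc1)c1c(OC)cc(OC)c2c(C(=O)c3ccc(OC)cc3OC)c(-c3ccc(OC)cc3)oc12 | intermediate
8 | 1-[3-(2,4-dihydroxybenzoyl)-4,6-dihydroxy-2-(4-hydroxyphenyl)-1-benzofuran-7-yl]-3-(4-hydroxyphenyl)propan-1-one (CNP0181782.0, achiral) | O=C(CCc1ccc(O)cc1)c1c(O)cc(O)c2c(C(=O)c3ccc(O)cc3O)c(-c3ccc(O)cc3)oc12 | target

Total step count: 5. Longest linear sequence: 4 steps (1 to 2 to 6 to 7 to 8; step 2 is the convergent branch).

Steps most likely to fail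

Step 4. The palladation of the crowded, trisubstituted push-pull alkene may be slow, its geometry may not equilibrate, the vinyl ether may be hydrolysed by the acid that the oxidant sets free, or palladium may desaturate the propanoyl chain. The fallback makes the same C3–C3a bond from an aryl iodide; it sets out from 2 and comes back at 7. Iodination of 2 with N-iodosuccinimide (DMF, 0 °C), directed ortho to the free phenol, would give 1-(2-hydroxy-3-iodo-4,6-dimethoxyphenyl)-3-(4-methoxyphenyl)propan-1-one F1. Oxa-Michael addition of F1 to 5 (Cs2CO3, DMF, 50 °C) would give (2Z)-3-{2-iodo-3,5-dimethoxy-6-[3-(4-methoxyphenyl)propanoyl]phenoxy}-1-(2,4-dimethoxyphenyl)-3-(4-methoxyphenyl)prop-2-en-1-one F2. An intramolecular Heck-type cyclisation of F2 (Pd(PPh3)4, K2CO3, DMF, 90 °C), which is redox-neutral and needs neither silver salt nor acid, would then give 7.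

Step 3. The ketone-chelated phenoxide may add too slowly, the addition may reverse, the phenoxide may attack through carbon, or the enolate of the propanoyl ketone may close onto the new vinylogous ester. The fallback attaches the acyl chain after the furan is closed; it sets out from 5 and comes back at 7. Commercial 3,5-dimethoxyphenol, which is neither chelated nor hindered, would add to 5 (Cs2CO3, MeCN, rt) to give (2Z)-3-(3,5-dimethoxyphenoxy)-1-(2,4-dimethoxyphenyl)-3-(4-methoxyphenyl)prop-2-en-1-one F3. Oxidative closure under the conditions of step 4, at either of the two equivalent ortho positions, would give (2,4-dimethoxyphenyl)[4,6-dimethoxy-2-(4-methoxyphenyl)-1-benzofuran-3-yl]methanone F4. Friedel–Crafts acylation of F4 with commercial 3-(4-methoxyphenyl)propanoyl chloride (SnCl4, CH2Cl2, −20 to 0 °C) should take place at C7, the less hindered of the two free positions of the benzo ring (C5 lies between two methoxy groups), to give 7.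

Step 5. The ethers without a neighbouring carbonyl group may be cleaved incompletely, or the electron-rich polyphenol may decompose on long exposure to BBr3. The fallback removes the six ethers in two stages by two different mechanisms; it sets out from 7 and comes back at 8. BCl3 (CH2Cl2, −78 to 0 °C) would cleave only the two methoxy groups that can form a six-membered boron chelate with a ketone, to give 1-[6-hydroxy-3-(2-hydroxy-4-methoxybenzoyl)-4-methoxy-2-(4-methoxyphenyl)-1-benzofuran-7-yl]-3-(4-methoxyphenyl)propan-1-one F5. The four remaining ethers would then be cleaved by nucleophilic demethylation with NaSEt (DMF, 130 °C; acidic work-up) to give 8.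

Further compounds
F1 | step 4 | 1-(2-hydroxy-3-iodo-4,6-dimethoxyphenyl)-3-(4-methoxyphenyl)propan-1-one | COc1ccc(CCC(=O)c2c(O)c(I)c(OC)cc2OC)cc1
F2 | step 4 | (2Z)-3-{2-iodo-3,5-dimethoxy-6-[3-(4-methoxyphenyl)propanoyl]phenoxy}-1-(2,4-dimethoxyphenyl)-3-(4-methoxyphenyl)prop-2-en-1-one | COc1ccc(cc1)/C(Oc1c(I)c(OC)cc(OC)c1C(=O)CCc1ccc(OC)cc1)=C/C(=O)c1ccc(OC)cc1OC
F3 | step 3 | (2Z)-3-(3,5-dimethoxyphenoxy)-1-(2,4-dimethoxyphenyl)-3-(4-methoxyphenyl)prop-2-en-1-one | COc1ccc(cc1)/C(Oc1cc(OC)cc(OC)c1)=C/C(=O)c1ccc(OC)cc1OC
F4 | step 3 | (2,4-dimethoxyphenyl)[4,6-dimethoxy-2-(4-methoxyphenyl)-1-benzofuran-3-yl]methanone | COc1ccc(cc1)-c1oc2cc(OC)cc(OC)c2c1C(=O)c1ccc(OC)cc1OC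
F5 | step 5 | 1-[6-hydroxy-3-(2-hydroxy-4-methoxybenzoyl)-4-methoxy-2-(4-methoxyphenyl)-1-benzofuran-7-yl]-3-(4-methoxyphenyl)propan-1-one | O=C(CCc1ccc(OC)cc1)c1c(O)cc(OC)c2c(C(=O)c3ccc(OC)cc3O)c(-c3ccc(OC)cc3)oc12
A1 | direct plan | 1-[4,6-bis(benzyloxy)-3-{[4-(benzyloxy)phenyl]ethynyl}-2-hydroxyphenyl]ethan-1-one | CC(=O)c1c(O)c(C#Cc2ccc(OCc3ccccc3)cc2)c(OCc2ccccc2)cc1OCc1ccccc1
A2 | direct plan | 2,4-bis(benzyloxy)-1-iodobenzene | Ic1ccc(OCc2ccccc2)cc1OCc1ccccc1
A3 | direct plan | 1-{4,6-bis(benzyloxy)-3-[2,4-bis(benzyloxy)benzoyl]-2-[4-(benzyloxy)phenyl]-1-benzofuran-7-yl}ethan-1-one | CC(=O)c1c(OCc2ccccc2)cc(OCc2ccccc2)c2c(C(=O)c3ccc(OCc4ccccc4)cc3OCc3ccccc3)c(-c3ccc(OCc4ccccc4)cc3)oc12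
A4 | direct plan | (2E)-1-{4,6-bis(benzyloxy)-3-[2,4-bis(benzyloxy)benzoyl]-2-[4-(benzyloxy)phenyl]-1-benzofuran-7-yl}-3-[4-(benzyloxy)phenyl]prop-2-en-1-one | O=C(/C=C/c1ccc(OCc2ccccc2)cc1)c1c(OCc2ccccc2)cc(OCc2ccccc2)c2c(C(=O)c3ccc(OCc4ccccc4)cc3OCc3ccccc3)c(-c3ccc(OCc4ccccc4)cc3)oc12
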